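**Strategy**

- Retrosynthetically the two O-benzyl groups are removed first, then C2–H and C3–O of the pyran (ring C) are cut together, leaving a flat, achiral 4H-chromene (flav-2-ene).
- The flavene goes back through C4–H to a flavylium cation, which is cut at C3–C4 and O1–C2 into a ring A salicylaldehyde and a ring B methyl ketone. The aldehyde is cut at the aryl–CH2 bond of its bibenzyl chain.
- Forward, the bibenzyl chain is joined first and the ring A phenol is unmasked. Ring C is then closed as the benzopyrylium, reduced at C4, and functionalised at C2 and C3 last; all three benzene rings are bought.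
- The enabling feature is the array O1–C2(H)(aryl)–C3(H)(OH) in ring C with aryl and OH trans. It is the syn H/OH adduct of a C2=C3 enol ether, and both O1 and the C2 aryl group send boron to C3.
- Both stereocentres (2R,3S) come from one reagent-controlled hydroboration with monoisopinocampheylborane from (+)-α-pinene. The trans relationship follows from syn addition and oxidation with retention.

Key step: step 7

Remark: the facial preference of monoisopinocampheylborane on the flav-2-ene is assumed to parallel that on 1-arylcycloalkenes, where the (+)-α-pinene reagent gives the spatially corresponding (1S,2R) alcohols; if it is reversed, the reagent from (−)-α-pinene is used in the same way.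

**Route**

Step 1
Reactants: 1 3-(benzyloxy)benzaldehyde
Product: 2 1-(benzyloxy)-3-ethenylbenzene
Conditions: Ph3PCH3Br, KOtBu, THF, 0 °C → rt
Reagents that add atoms: methyltriphenylphosphonium bromide, C[P+](c1ccccc1)(c1ccccc1)c1ccccc1.[Br-]
Why: Wittig methylenation of an aromatic aldehyde with the non-stabilised ylide is routine, creates no stereocentre and leaves the benzyl ether untouched.

Step 2
Reactants: 2 1-(benzyloxy)-3-ethenylbenzene; 3 2-bromo-4,6-dimethoxybenzaldehyde
Product: 5 2-[2-(3-benzyloxyphenyl)ethyl]-4,6-dimethoxybenzaldehyde, via B-alkyl-9-BBN 4 (not isolated)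
Conditions: 9-BBN (0.5 M in THF), 0 °C → rt; then 3 M aq K3PO4; then 3, PdCl2(dppf) (5 mol %), THF/DMF, 60 °C
Reagents that add atoms: none
Why: 9-BBN places boron on the terminal carbon of the styrene, and the borane, converted to its hydroxyborate by aqueous base before the aldehyde-bearing bromide is added, should undergo B-alkyl Suzuki–Miyaura coupling with the ortho-formyl aryl bromide, whose formyl group favours oxidative addition.

Step 3
Reactants: 5 2-[2-(3-benzyloxyphenyl)ethyl]-4,6-dimethoxybenzaldehyde
Product: 6 2-[2-(3-benzyloxyphenyl)ethyl]-6-hydroxy-4-methoxybenzaldehyde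
Conditions: MgI2·OEt2 (2 equiv), toluene, 80 °C; then 1 M HCl
Reagents that add atoms: none
Why: Chelation-controlled demethylation, in which magnesium bound between the formyl oxygen and the ortho methoxy oxygen activates only that methyl group for attack by iodide, should spare the para methoxy group and the remote benzyl ether.

Step 4
Reactants: 7 acetosyringone (1-(4-hydroxy-3,5-dimethoxyphenyl)ethanone)
Product: 8 1-(4-benzyloxy-3,5-dimethoxyphenyl)ethanone
Conditions: BnBr, K2CO3, DMF, 60 °C
Reagents that add atoms: benzyl bromide, BrCc1ccccc1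
Why: Williamson etherification of the acidic para-acyl phenol should proceed cleanly in DMF despite the two flanking methoxy groups.

Step 5
Reactants: 6 2-[2-(3-benzyloxyphenyl)ethyl]-6-hydroxy-4-methoxybenzaldehyde; 8 1-(4-benzyloxy-3,5-dimethoxyphenyl)ethanone
Product: 10 2-(4-benzyloxy-3,5-dimethoxyphenyl)-5-[2-(3-benzyloxyphenyl)ethyl]-7-methoxychromenylium tetrafluoroborate, via 2-hydroxychalcone 9 (not isolated)
Conditions: HBF4·OEt2, AcOH/EtOAc, rt; then Et2O (precipitation)
Reagents that add atoms: tetrafluoroboric acid (as its diethyl ether complex), [H+].F[B-](F)(F)F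
Why: Acid-mediated aldol condensation forms C3–C4 of the 2-hydroxychalcone, whose phenol then adds to the protonated ketone and loses water (O1–C2) to give the aromatic benzopyrylium cation, the classical flavylium salt synthesis, with the non-nucleophilic counter-ion sparing the benzyl ethers.

Step 6
Reactants: 10 2-(4-benzyloxy-3,5-dimethoxyphenyl)-5-[2-(3-benzyloxyphenyl)ethyl]-7-methoxychromenylium tetrafluoroborate
Product: 11 2-(4-benzyloxy-3,5-dimethoxyphenyl)-5-[2-(3-benzyloxyphenyl)ethyl]-7-methoxy-4H-chromene
Conditions: LiAlH4, THF, −20 → 0 °C; aq NaOH work-up; Et3N-washed silica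
Reagents that add atoms: none
Why: Hydride reduction of 2-arylbenzopyrylium salts with an aluminium hydride is known to deliver hydride to the unsubstituted C4 rather than the aryl-bearing C2, giving the 4H-chromene, which is kept acid-free because its enol ether is acid-labile; no stereocentre is formed.

Step 7
Reactants: 11 2-(4-benzyloxy-3,5-dimethoxyphenyl)-5-[2-(3-benzyloxyphenyl)ethyl]-7-methoxy-4H-chromene
Product: 13 (2R,3S)-2-(4-benzyloxy-3,5-dimethoxyphenyl)-5-[2-(3-benzyloxyphenyl)ethyl]-7-methoxychroman-3-ol, via flavan-3-yl(isopinocampheyl)borane 12 (not isolated)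
Conditions: IpcBH2 [from (+)-α-pinene, enantiopure THF stock solution, 1.2 equiv], THF, −25 → 0 °C; then 3 M NaOH, 30% H2O2, 0 °C
Reagents that add atoms: hydrogen peroxide, OO
Why: Proposed new method: the B–H bond of monoisopinocampheylborane should add across the C2=C3 enol ether bond through a concerted four-centre transition state, with boron at C3 because both the ring oxygen O1 and the C2 aryl group stabilise positive charge at C2, and alkaline hydrogen peroxide then converts C3–B into C3–OH by a 1,2-shift with retention. The closest known reactions are the racemic hydroboration–oxidation of 4H-flav-2-enes to 2,3-trans-flavan-3-ols and the monoisopinocampheylborane hydroboration of 1-arylcycloalkenes to trans-2-arylcycloalkanols, of which this is the enantioselective ring-oxygen analogue. No ring is closed, since ring C is already in place. The relative configuration (aryl at C2 and OH at C3 trans) is fixed by suprafacial addition and retentive oxidation, and the absolute configuration (2R,3S) by the isopinocampheyl group on boron. The step needs enantioface selectivity, which rests on the reagent alone because the substrate is flat and achiral; regioselectivity is secured by the polarisation of the alkene and chemoselectivity by the absence of any other alkene or reducible group. Cold oxidation limits β-elimination of the β-aryloxy borane, and crystallisation of 13 can raise the enantiopurity if needed.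

Step 8
Reactants: 13 (2R,3S)-2-(4-benzyloxy-3,5-dimethoxyphenyl)-5-[2-(3-benzyloxyphenyl)ethyl]-7-methoxychroman-3-ol
Product: 14 (2R,3S)-2-(4-hydroxy-3,5-dimethoxyphenyl)-5-[2-(3-hydroxyphenyl)ethyl]-7-methoxychroman-3-ol (CNP0118545.1)
Conditions: H2 (1 atm), Pd/C, EtOAc/MeOH, rt
Reagents that add atoms: none
Why: Hydrogenolysis of the two aryl benzyl ethers over Pd/C under neutral conditions should free both phenols while the methyl ethers, the secondary alcohol and the cyclic aryl ether of ring C stay intact, so neither stereocentre is touched.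

**Compound list**

1 | 3-(benzyloxy)benzaldehyde | O=Cc1cccc(OCc2ccccc2)c1 | starting material
2 | 1-(benzyloxy)-3-ethenylbenzene | C=Cc1cccc(OCc2ccccc2)c1 | intermediate
3 | 2-bromo-4,6-dimethoxybenzaldehyde | COc1cc(OC)c(C=O)c(Br)c1 | starting material
4 | 9-[2-(3-benzyloxyphenyl)ethyl]-9-borabicyclo[3.3.1]nonane | C(Cc1cccc(OCc2ccccc2)c1)B1C2CCCC1CCC2 | intermediate (not isolated)
5 | 2-[2-(3-benzyloxyphenyl)ethyl]-4,6-dimethoxybenzaldehyde | COc1cc(OC)c(C=O)c(CCc2cccc(OCc3ccccc3)c2)c1 | intermediate
6 | 2-[2-(3-benzyloxyphenyl)ethyl]-6-hydroxy-4-methoxybenzaldehyde | COc1cc(O)c(C=O)c(CCc2cccc(OCc3ccccc3)c2)c1 | intermediate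
7 | acetosyringone, 1-(4-hydroxy-3,5-dimethoxyphenyl)ethanone | CC(=O)c1cc(OC)c(O)c(OC)c1 | starting material
8 | 1-(4-benzyloxy-3,5-dimethoxyphenyl)ethanone | CC(=O)c1cc(OC)c(OCc2ccccc2)c(OC)c1 | intermediate
9 | (E)-1-(4-benzyloxy-3,5-dimethoxyphenyl)-3-{2-[2-(3-benzyloxyphenyl)ethyl]-6-hydroxy-4-methoxyphenyl}prop-2-en-1-one | COc1cc(O)c(/C=C/C(=O)c2cc(OC)c(OCc3ccccc3)c(OC)c2)c(CCc2cccc(OCc3ccccc3)c2)c1 | intermediate (not isolated)
10 | 2-(4-benzyloxy-3,5-dimethoxyphenyl)-5-[2-(3-benzyloxyphenyl)ethyl]-7-methoxychromenylium tetrafluoroborate | COc1cc(CCc2cccc(OCc3ccccc3)c2)c2ccc(-c3cc(OC)c(OCc4ccccc4)c(OC)c3)[o+]c2c1.F[B-](F)(F)F | intermediate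
11 | 2-(4-benzyloxy-3,5-dimethoxyphenyl)-5-[2-(3-benzyloxyphenyl)ethyl]-7-methoxy-4H-chromene | COc1cc(CCc2cccc(OCc3ccccc3)c2)c2c(c1)OC(c1cc(OC)c(OCc3ccccc3)c(OC)c1)=CC2 | intermediate
12 | [2,3-trans-2-(4-benzyloxy-3,5-dimethoxyphenyl)-5-[2-(3-benzyloxyphenyl)ethyl]-7-methoxychroman-3-yl](isopinocampheyl)borane, boron on the C3 face later taken by OH, isopinocampheyl group from (+)-α-pinene | COc1cc(CCc2cccc(OCc3ccccc3)c2)c2c(c1)O[C@H](c1cc(OC)c(OCc3ccccc3)c(OC)c1)[C@@H](B[C@@H]1C[C@@H]3C[C@H]([C@H]1C)C3(C)C)C2 | intermediate (not isolated)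
13 | (2R,3S)-2-(4-benzyloxy-3,5-dimethoxyphenyl)-5-[2-(3-benzyloxyphenyl)ethyl]-7-methoxychroman-3-ol | COc1cc(CCc2cccc(OCc3ccccc3)c2)c2c(c1)O[C@H](c1cc(OC)c(OCc3ccccc3)c(OC)c1)[C@@H](O)C2 | intermediate
14 | (2R,3S)-2-(4-hydroxy-3,5-dimethoxyphenyl)-5-[2-(3-hydroxyphenyl)ethyl]-7-methoxychroman-3-ol (CNP0118545.1) | COc1cc(CCc2cccc(O)c2)c2c(c1)O[C@H](c1cc(OC)c(O)c(OC)c1)[C@@H](O)C2 | target

**Step count**

Total: 8 steps. Longest linear sequence: 7 steps (steps 1, 2, 3, 5, 6, 7, 8, from 1 to 14); step 4 is the one-step branch to the ring B ketone.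

**Steps most likely to fail**

Step 7 (new method). The ring oxygen may alter the steric picture taken from carbocyclic models, so enantioface selection could be poor. Addition to the electron-rich trisubstituted enol ether could also be slow, and the β-aryloxy borane could open ring C by β-elimination. The fallback uses known chemistry and takes the stereochemistry from resolution instead of reagent control. It sets out from 11: hydroboration with BH3·THF and oxidation with NaOH/H2O2, the established route from flav-2-enes to 2,3-trans-flavan-3-ols, should give the racemic trans-flavan-3-ol F1. Acylation with (1S)-(−)-camphanic chloride (Et3N, DMAP, CH2Cl2) should give the (2R,3S) camphanate F2 and the (2S,3R) camphanate F3, which are separated by crystallisation or chromatography. Saponification of the (2R,3S) ester (LiOH, THF/MeOH/H2O, rt) returns to the route at 13.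

Step 6. Hydride may be delivered partly to C2, giving the 2H-flav-3-ene, and the acid-sensitive enol ether may hydrate or disproportionate during isolation. The fallback also covers loss of a benzyl ether in the strong acid of step 5, because it avoids the flavylium salt. It sets out from 6 and 8: Claisen–Schmidt condensation (KOH, EtOH, rt) should give chalcone 9, here isolated. Hydrogenation of only the enone C=C over Pd/C poisoned with Ph2S (H2, 1 atm, EtOAc), conditions that spare benzyl ethers and aryl ketones, should give the dihydrochalcone F4. Cyclodehydration of this ketone through its cyclic hemiketal (catalytic TsOH, toluene, water removal, short reaction time) comes back to the route at 11.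

Step 3. Ether cleavage may be incomplete, or iodide may also attack the benzyl ether under forcing conditions. The fallback moves the demethylation ahead of the coupling, where no benzyl ether is present. It sets out from 3: BCl3 (CH2Cl2, −78 → 0 °C), the standard chelation-controlled cleavage of a methoxy group ortho to a formyl group, should give 2-bromo-6-hydroxy-4-methoxybenzaldehyde F5. B-alkyl Suzuki–Miyaura coupling of this bromide, carried as its phenoxide with extra K3PO4, with borane 4 made from 2 as in step 2, comes back to the route at 6.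

**Further compounds**

F1 | step 7 | racemic 2,3-trans-2-(4-benzyloxy-3,5-dimethoxyphenyl)-5-[2-(3-benzyloxyphenyl)ethyl]-7-methoxychroman-3-ol (both enantiomers written) | COc1cc(CCc2cccc(OCc3ccccc3)c2)c2c(c1)O[C@H](c1cc(OC)c(OCc3ccccc3)c(OC)c1)[C@@H](O)C2.COc1cc(CCc2cccc(OCc3ccccc3)c2)c2c(c1)O[C@@H](c1cc(OC)c(OCc3ccccc3)c(OC)c1)[C@H](O)C2
F2 | step 7 | (2R,3S)-2-(4-benzyloxy-3,5-dimethoxyphenyl)-5-[2-(3-benzyloxyphenyl)ethyl]-7-methoxychroman-3-yl (1S,4R)-camphanate | COc1cc(CCc2cccc(OCc3ccccc3)c2)c2c(c1)O[C@H](c1cc(OC)c(OCc3ccccc3)c(OC)c1)[C@@H](OC(=O)[C@@]34CC[C@@](C)(C(=O)O3)C4(C)C)C2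
F3 | step 7 | (2S,3R)-2-(4-benzyloxy-3,5-dimethoxyphenyl)-5-[2-(3-benzyloxyphenyl)ethyl]-7-methoxychroman-3-yl (1S,4R)-camphanate | COc1cc(CCc2cccc(OCc3ccccc3)c2)c2c(c1)O[C@@H](c1cc(OC)c(OCc3ccccc3)c(OC)c1)[C@H](OC(=O)[C@@]34CC[C@@](C)(C(=O)O3)C4(C)C)C2
F4 | step 6 | 1-(4-benzyloxy-3,5-dimethoxyphenyl)-3-{2-[2-(3-benzyloxyphenyl)ethyl]-6-hydroxy-4-methoxyphenyl}propan-1-one | COc1cc(O)c(CCC(=O)c2cc(OC)c(OCc3ccccc3)c(OC)c2)c(CCc2cccc(OCc3ccccc3)c2)c1
F5 | step 3 | 2-bromo-6-hydroxy-4-methoxybenzaldehyde | COc1cc(O)c(C=O)c(Br)c1
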